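I decide to follow the J that is left, not the E that is made.

| flask | X | J | Z | remark | time |
|---|---|---|---|---|---|
| summer | 0.40 M | 0.32 M | 5.7 mM | run made earlier |  |
| midnight | 0.40 M | 0.32 M | 8.5 mM | run made earlier |  |
| dawn | 0.40 M | 0.32 M | 11 mM | run made earlier |  |
| delta | 0.40 M | 0.320 M | 5.0 mM |  | 30 min |
| zeta | 0.40 M | 0.320 M | 8.0 mM |  | 30 min |
| alpha | 0.40 M | 0.320 M | 12 mM |  | 30 min |

- summer (time / min: E / %): 3.00: 11; 6.00: 22; 10.0: 37; 12.0: 39; 15.0: 48
- midnight (time / min: E / %): 1.33: 10; 4.00: 21; 8.00: 40; 10.0: 46; 15.0: 56
- dawn (time / min: E / %): 3.00: 21; 6.00: 37; 10.0: 56; 12.0: 57; 15.0: 62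

(each reading ± 1.5 percentage points)

- "hardly changes" means that all values lie within two and a half points (for a concentration: within two and a half percent of the largest)

- amount of E at the end, in percent of the X charged for delta, zeta, alpha, in this order
- the course of these numbers from the first flask to the last (falls, then rises / falls all the way / hardly changes / rises, then falls / rises all the way)

Step 1. I take one E per J. J is then the limiting reagent, and E can reach 80.0 % of the X charged. Let f be the fraction of J left, read from E over that ceiling.

Step 2. Time and the Z charged seem to count as their product Z·t. Summer at 15.0 min and midnight at 10.0 min have nearly equal products, and they read 48 % and 46 %.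

Step 3. The last midnight reading gives f = 0.300. From it I get 0.00944 mM⁻¹ min⁻¹. This is the catalyst constant κ, which is −ln f per unit of Z·t. It is a reading: the last summer and dawn readings give 0.0107 mM⁻¹ min⁻¹ and 0.00904 mM⁻¹ min⁻¹, so the summer reading stands higher than the dawn reading.

Step 4. In my reckoning J starts to fall at κ·Z of its charge per minute: 0.0472 min⁻¹ in delta and 0.113 min⁻¹ in alpha. That rate shrinks with f. By 30 min it stands at 24.3 % of its start in delta, 10.4 % in zeta and 3.34 % in alpha. So in my reckoning alpha starts faster than delta but ends slower.

Step 5. I get E of 60.6 %, 71.7 % and 77.3 %. The second gain is smaller than the first.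

Step 6. The forecast gives 61 %, 72 % and 77 %, and rises all the way: “I expect a steady rise towards the ceiling”.

Step 7. The flasks give 60.9 %, 70.4 % and 75.6 %, and rises all the way.

    X + Z ⇌ D (K = 1.10 M⁻¹, k = 1950 M⁻¹ min⁻¹)
    J + D → G (k = 65.7 M⁻¹ min⁻¹)
    G → L + Q (k = 82.3 min⁻¹)
    Q → Z + E (k = 6.30 min⁻¹)

Step 8. For delta, κ gave 24.3 % of J left and the flask holds 24 %; for alpha it gave 3.34 % and the flask holds more, 5.4 %. In delta at 30.0 min, the half-life of D by its step with J is 0.14 min, far shorter than the run, D is made and used up at a ratio of 0.998, and the catalyst stands as D 12.9 %, G 0.786 %, Q 10.4 % and Z, the resting state, 75.9 %.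

(Readings and results were generated by integration with constants of no real substance; noise was put on by code.)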